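**Remarks on the chemistry (assumptions)**

- 4-(Benzyloxy)-3,5-dimethoxybenzaldehyde (the benzyl ether of syringaldehyde) and 5-bromo-2H-pyran-2-one are taken as purchasable starting materials.
- A 3,5-dimethoxy-4-oxygenated benzaldehyde has no oxygen ortho to the formyl group, so it cannot close the lactone of coumarin A with N-acetylglycine. The missing C2 hydroxyl is therefore installed first (steps 1 to 3).
- The chlorocyclobutenone 15 is reached through a symmetrical bis(aryloxy) squarate. The position of its carbinol carbon then follows from mechanism and not from a small difference in carbonyl reactivity.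

## Structural features

The target is an unsymmetrical dimer of two 6,8-dimethoxy-7-oxygenated coumarins. Coumarin A carries the free 7-OH and, at C3, an ether oxygen that is at the same time the C7' oxygen of coumarin B, whose C3'=C4' bond is unsubstituted. There is no stereocentre, so the whole problem is one of regiochemistry and chemoselectivity. Each benzene ring bears four contiguous oxygens (C6, C7, C8, C8a) beside a single C5–H. The linking oxygen joins an enol carbon alpha to a lactone carbonyl (C3) to an aryl carbon flanked by two methoxy groups (C7'), a crowded ether that is hard to make by substitution on an arene. The fragile groups are the two lactones (hydroxide, alkoxide, strong hydride), the electron-poor C3'=C4' alkene (hydrogenation) and the one free phenol, which must be told apart from four methyl ethers and is carried as a benzyl ether. The real difficulty is the C3–O–C7' bond together with the fully substituted oxygen pattern of the benzene ring of coumarin B. The key step uses the fact that C6', C7' and C8' carry adjacent oxygens next to C5'–H. This is the pattern a squaric acid-derived cyclobutenone delivers when it is fused onto the C5=C6 bond of a 2-pyranone: the carbonyl carbon becomes C8', the aryloxy carbon C7', the methoxy carbon C6', the CHCl carbon C5', and the pyranone supplies C4a', C8a' and the finished lactone. The ether is thus made at the squarate stage as an acyl-type substitution, where it is easy.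

## Logic of the disconnections

**23 back to 21.** The last two operations touch oxygen only: the C7–O benzyl bond of 22 is cleaved to give 23, and the C8'–O methyl bond of 22 is made from 21. Cutting here leaves the one hydroxyl that the ring-forming step necessarily produces (C8') as the only free OH, so methylation needs no selectivity. The demand is a debenzylation that spares four methyl ethers, two lactones and the C3'=C4' alkene.

**21 back to 15 and 17.** Two bonds of the benzene ring of coumarin B are cut, C4a'–C5' and C8'–C8a'. This removes a whole ring and splits the molecule into a four-carbon piece that holds all three adjacent oxygens with the ether already in place (15) and an intact pyranone (17). The forward step must couple at C4 of 15, open the four-membered ring and close onto C6 of the pyranone.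

**17 back to 16.** The C5–Sn bond is cut to the bromide 16; the demand is a palladium-catalysed stannylation that does not consume the product by homocoupling.

**15 back to 13.** The C4–Cl bond of 15 is traced to the C4–OH of 14, and the C3–OMe bond of 14 to a C3–aryloxy bond in 13. Only the beta carbon of the enone can exchange its substituent by addition–elimination, so methanol must enter at C3 and the aryloxy group at C2 must stay. The demands are a neutral chlorination and an exchange mild enough for a 4-hydroxycyclobutenone.

**13 back to 10 and 9.** The C4–H bond of 13 comes from mono-reduction of the symmetrical diester 12, in which both carbonyls are equivalent. The two C–O bonds of 12 are cut to the dichloride 11 (from 10) and two equivalents of 9, one of which is returned when 13 is converted into 14. The demand is O-attack of the ambident enol 9 and a hydride that stops after one carbonyl.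

**9 back to 6 and 7.** The C3–O bond of 9 is traced to the C3–N bond of 8, and the pyranone of coumarin A (C3–C4 and O1–C2) to a condensation of 6 with 7. This is the standard way to place a heteroatom at C3 of a coumarin; it requires an ortho-hydroxy aldehyde.

**6 back to 1.** The C2–O bond of 6 is cut to the C2–Br bond of 2 (through the acetal 3), and C2–Br to C2–H of 1. Both free ring positions of 1 are equivalent, so the bromination has only one outcome; the price is two steps of aldehyde masking and unmasking around the organolithium.

## Other disconnections considered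

**Alternative 1:** The cut is at O1–C8a and O1'–C8a' of both lactones. It leads to the diacid A2, (Z)-3-[4-(benzyloxy)-3,5-dimethoxyphenyl]-2-{4-[(E)-2-carboxyethenyl]-2,6-dimethoxyphenoxy}prop-2-enoic acid, in which the linking ether already exists as an alpha-aryloxy acrylate. In the forward step a flavin photocatalyst under oxygen would turn each acrylic acid so that the carboxyl faces the ring, then oxidise each arene by one electron so that the carboxylate closes onto an ortho carbon. The product A1 is identical with 22.
- In favour: both pyranones form in one operation; each ring has two equivalent ortho positions, so there is no regiochemical issue; no ortho oxygen has to be pre-installed, which is exactly what costs steps 1 to 3 of the chosen plan. On step economy and on fit to cheap 3,5-dimethoxy-4-hydroxyphenyl building blocks this alternative is the better one.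
- Against: the precedent for this oxidative lactonisation lies with simple cinnamic acids. Ring A needs geometric inversion and oxidation of a trisubstituted alpha-aryloxy acrylate. Two independent closures must both succeed in one molecule, and the benzylic ether and the product coumarins are themselves open to photo-oxidation or photodimerisation.
- Comparison: on structure the two plans are equal (no stereochemistry, same protected product). On mechanism the chosen plan relies on polar and pericyclic steps whose regiochemistry is locked by connectivity, whereas A1 depends on redox matching of two different arenes; both extend known chemistry to a new substrate class.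

**Alternative 2:** The cut is at C4'–C4a' and O1'–C2' of the pyran ring of coumarin B. It leads to the aryl propargyl ether A4, 7-(benzyloxy)-3-[2,6-dimethoxy-3-(prop-2-yn-1-yloxy)phenoxy]-6,8-dimethoxycoumarin. Heating would bring about Claisen rearrangement to the single free ortho position, enolisation, a 1,5-hydrogen shift and oxa-6-electron closure to the 2H-chromene A3.
- In favour: this cascade is a long-established chromene synthesis, so the key step itself is better precedented than the chosen one. Its regiochemistry is fixed by the one open ortho carbon. A3 is two steps from the target (allylic oxidation of C2' to 22, then debenzylation), which equals the chosen plan.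
- Against: the step forms neither the C3–O–C7' ether nor any ring oxygen. A4 must already contain that ether on a 1,2,3,4-tetraoxygenated benzene with four differently substituted oxygens, so the difficulty is only moved into the precursor. At about 200 °C a 2-methylbenzofuran pathway can compete, and the later oxidation of the C2' methylene must spare the benzyl CH2.
- Comparison: structure equal; the mechanism is more reliable in the key step but less so in the oxidation; the overall step count is expected to be no lower, because the precursor is harder than 15.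

**Alternative 3:** The cut is at C3–C4 of coumarin A. It leads to the ester A6, methyl 4-(benzyloxy)-2-({[(6,8-dimethoxy-2-oxo-2H-chromen-7-yl)oxy]acetyl}oxy)-3,5-dimethoxybenzoate. Base would form the enolate of the aryloxyacetate, which attacks the methyl ester carbon in a Dieckmann closure to give the 4-hydroxycoumarin A5.
- In favour: coumarin B enters intact with all its oxygens in place, and closure of O-acyl salicylates to 4-hydroxycoumarins is standard. On precedent, convergence and probably total step count this alternative is the better one.
- Against: C4 ends at the wrong oxidation level. The hydroxyl must be removed by sulfonylation and palladium-catalysed hydride reduction, so A5 is three steps from the target against two for 21. The enolate of an aryl ester can also expel the salicylate oxygen (ketene formation) before C-acylation, and strong base meets the lactone of coumarin B.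
- Comparison: structure equal; the mechanism is more secure in the ring closure and less so in the deoxygenation of a hindered 4-sulfonate; the endgame is one step longer, the whole route probably shorter.

Key step: step 12

## Route

Step 1
Reactants: 1 4-(benzyloxy)-3,5-dimethoxybenzaldehyde
Product: 2 4-(benzyloxy)-2-bromo-3,5-dimethoxybenzaldehyde
Conditions: NBS, MeCN, 0 °C to rt, dark
Reagents that add atoms: N-bromosuccinimide, O=C1CCC(=O)N1Br
Why: Electrophilic aromatic bromination; the two free ring positions are equivalent and each is ortho and para to a methoxy group, so only one monobromide can form, and ionic conditions in the dark leave the benzylic CH2 and the aldehyde alone.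

Step 2
Reactants: 2 4-(benzyloxy)-2-bromo-3,5-dimethoxybenzaldehyde
Product: 3 2-[4-(benzyloxy)-2-bromo-3,5-dimethoxyphenyl]-1,3-dioxolane
Conditions: HOCH2CH2OH, p-TsOH (cat.), toluene, reflux, azeotropic removal of water
Reagents that add atoms: ethane-1,2-diol, OCCO
Why: Acid-catalysed acetal formation masks the aldehyde against the organolithium and the peroxide of step 3.

Step 3
Reactants: 3 2-[4-(benzyloxy)-2-bromo-3,5-dimethoxyphenyl]-1,3-dioxolane
Product: 6 4-(benzyloxy)-2-hydroxy-3,5-dimethoxybenzaldehyde, via lithium aryltrimethoxyborate 4 (not isolated), via dioxolanyl phenol 5 (not isolated)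
Conditions: n-BuLi, THF, −78 °C; B(OMe)3, −78 °C to rt; 30% H2O2, 0 °C; Na2S2O3; 2 M HCl, rt
Reagents that add atoms: hydrogen peroxide, OO; water, O
Why: Bromine–lithium exchange at −78 °C is faster than attack on the benzyl ether, the aryl anion is trapped as borate 4, and peroxide triggers the 1,2-shift of aryl from boron to oxygen so that the hydroxyl of 5 stands exactly where bromine stood; excess peroxide is destroyed before aqueous acid unmasks the aldehyde, which avoids a Dakin-type oxidation.

Step 4
Reactants: 6 4-(benzyloxy)-2-hydroxy-3,5-dimethoxybenzaldehyde; 7 N-acetylglycine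
Product: 8 N-[7-(benzyloxy)-6,8-dimethoxy-2-oxo-2H-chromen-3-yl]acetamide
Conditions: NaOAc, Ac2O, 120 °C
Reagents that add atoms: none
Why: Erlenmeyer–Plöchl azlactone condensation under Perkin conditions; the azlactone formed from 7 condenses with the aldehyde and is opened by the ortho phenol oxygen, which closes the lactone, the established route from salicylaldehydes to 3-acetamidocoumarins.

Step 5
Reactants: 8 N-[7-(benzyloxy)-6,8-dimethoxy-2-oxo-2H-chromen-3-yl]acetamide
Product: 9 7-(benzyloxy)-3-hydroxy-6,8-dimethoxy-2H-chromen-2-one
Conditions: 3 M HCl, 1,4-dioxane, 90 °C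
Reagents that add atoms: water, O
Why: Acid hydrolysis of the enamide: protonation at C4, addition of water to the N-acyliminium carbon C3 and loss of acetamide give the alpha-keto lactone, which rests as its enol 9; a benzyl aryl ether should tolerate dilute HCl.

Step 6
Reactants: 10 squaric acid (3,4-dihydroxycyclobut-3-ene-1,2-dione)
Product: 11 3,4-dichlorocyclobut-3-ene-1,2-dione
Conditions: (COCl)2, DMF (cat.), CH2Cl2, rt
Reagents that add atoms: oxalyl chloride, O=C(Cl)C(=O)Cl
Why: Chlorination of the two vinylogous acid hydroxyls through the chloroiminium salt formed from DMF, the standard preparation of the squaric dichloride.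

Step 7
Reactants: 11 3,4-dichlorocyclobut-3-ene-1,2-dione; 9 7-(benzyloxy)-3-hydroxy-6,8-dimethoxy-2H-chromen-2-one (2 equiv)
Product: 12 3,4-bis{[7-(benzyloxy)-6,8-dimethoxy-2-oxo-2H-chromen-3-yl]oxy}cyclobut-3-ene-1,2-dione
Conditions: iPr2NEt, CH2Cl2, −40 °C to rt
Reagents that add atoms: none
Why: Two successive addition–elimination reactions at the vinylogous acid chloride carbons; the hard enol oxygen of 9 should attack in preference to C4 with an acyl-type electrophile, as in the preparation of diaryl squarates from phenols.

Step 8
Reactants: 12 3,4-bis{[7-(benzyloxy)-6,8-dimethoxy-2-oxo-2H-chromen-3-yl]oxy}cyclobut-3-ene-1,2-dione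
Product: 13 2,3-bis{[7-(benzyloxy)-6,8-dimethoxy-2-oxo-2H-chromen-3-yl]oxy}-4-hydroxycyclobut-2-en-1-one (racemic)
Conditions: LiAlH(OtBu)3, THF, −78 °C; pH 7 buffer
Reagents that add atoms: none
Why: Mono-reduction of a squaric diester with a bulky, mild hydride stops at the 4-hydroxycyclobutenone because the remaining carbonyl becomes a vinylogous ester; 12 is symmetrical, so no regiochemical question arises, the lactones are inert at −78 °C, and the new stereocentre C4 is racemic and later destroyed.

Step 9
Reactants: 13 2,3-bis{[7-(benzyloxy)-6,8-dimethoxy-2-oxo-2H-chromen-3-yl]oxy}-4-hydroxycyclobut-2-en-1-one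
Product: 14 2-{[7-(benzyloxy)-6,8-dimethoxy-2-oxo-2H-chromen-3-yl]oxy}-4-hydroxy-3-methoxycyclobut-2-en-1-one (racemic)
Conditions: MeOH, Et3N, CH2Cl2, 0 °C
Reagents that add atoms: methanol, CO
Why: Vinylogous transesterification by conjugate addition–elimination: methanol can attack only C3, the beta carbon of the enone, where the aryloxide (enol 9, recovered) is a good leaving group, whereas the aryloxy group on the alpha carbon C2 cannot leave this way, so the oxygen pattern of 14 is fixed by mechanism.

Step 10
Reactants: 14 2-{[7-(benzyloxy)-6,8-dimethoxy-2-oxo-2H-chromen-3-yl]oxy}-4-hydroxy-3-methoxycyclobut-2-en-1-one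
Product: 15 4-chloro-2-{[7-(benzyloxy)-6,8-dimethoxy-2-oxo-2H-chromen-3-yl]oxy}-3-methoxycyclobut-2-en-1-one (racemic)
Conditions: Me2C=C(Cl)NMe2, CH2Cl2, 0 °C to rt
Reagents that add atoms: 1-chloro-N,N,2-trimethylprop-1-en-1-amine, CC(C)=C(Cl)N(C)C
Why: The alpha-chloroenamine turns the alcohol into an imidate-type leaving group that chloride displaces under neutral conditions, a known alcohol-to-chloride conversion that avoids the acid which would ionise the alkoxy-substituted cyclobutenyl system; C4 stays racemic.

Step 11
Reactants: 16 5-bromo-2H-pyran-2-one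
Product: 17 5-(tributylstannyl)-2H-pyran-2-one
Conditions: (Bu3Sn)2, Pd(PPh3)4 (5 mol %), 1,4-dioxane, 90 °C
Reagents that add atoms: hexabutyldistannane, CCCC[Sn](CCCC)(CCCC)[Sn](CCCC)(CCCC)CCCC
Why: Palladium-catalysed stannylation of a vinyl bromide with a distannane (insertion of zerovalent palladium into C5–Br, transmetalation with the Sn–Sn bond, reductive elimination), a method established for halo-2-pyranones; an excess of distannane suppresses homocoupling.

Step 12
Reactants: 15 4-chloro-2-{[7-(benzyloxy)-6,8-dimethoxy-2-oxo-2H-chromen-3-yl]oxy}-3-methoxycyclobut-2-en-1-one; 17 5-(tributylstannyl)-2H-pyran-2-one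
Product: 21 7-(benzyloxy)-3-[(8-hydroxy-6-methoxy-2-oxo-2H-chromen-7-yl)oxy]-6,8-dimethoxy-2H-chromen-2-one, via pyranonyl cyclobutenone 18 (not isolated), via dienylketene 19 (not isolated), via cyclohexadienone tautomer 20 (not isolated)
Conditions: Pd2(dba)3 (2.5 mol %), tri(2-furyl)phosphine (10 mol %), 1,4-dioxane, 50 °C, then 100 °C
Reagents that add atoms: none
Why: Proposed new method: zerovalent palladium inserts into the allylic, alpha-keto C4–Cl bond of 15, the pyranonyl group is transferred from tin, and reductive elimination at C4 (not at the aryloxy-bearing C2, which would break the vinylogous ester and create a quaternary carbon) gives 18 with the new C4a'–C5' bond. At 100 °C 18 opens by thermal conrotatory 4-electron cleavage of the C1–C4 bond to a vinylketene; the isomer with the pyranonyl group turned outward can only reclose to 18, so the material drains through 19, in which the pyranone C5=C6 bond lies next to the ketene. The one ring that is built closes by thermal disrotatory 6-electron electrocyclisation of the triene made of the ketene C=C, the methoxy-substituted alkene and pyranone C5=C6, forming C8'–C8a' and giving 20; from pyranone C5 the only double bond is C5=C6, so closure cannot go toward C4 and the ring oxygen must end on C8a'. Loss of the C8a' hydrogen by enolisation aromatises 20 to 21 and makes the sequence irreversible. The oxygen pattern follows from the connectivity of 15: the carbonyl carbon becomes C8'–OH, the aryloxy carbon C7', the methoxy carbon C6' and the CHCl carbon C5'–H. No stereocentre survives, since C4 of 18 and C8a' of 20 are transient and racemic. The closest known reaction type is the Stille coupling of 4-chlorocyclobut-2-enones with alkenyl, aryl and heteroaryl stannanes followed by thermal benzannulation to phenols; not yet shown are a 2-pyranon-5-yl stannane as the 2-electron partner and a 2-aryloxy-3-methoxy cyclobutenone, but the weakly aromatic pyranone should give up its C5=C6 bond more readily than the furans and benzenes known to react.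

Step 13
Reactants: 21 7-(benzyloxy)-3-[(8-hydroxy-6-methoxy-2-oxo-2H-chromen-7-yl)oxy]-6,8-dimethoxy-2H-chromen-2-one
Product: 22 7-(benzyloxy)-3-[(6,8-dimethoxy-2-oxo-2H-chromen-7-yl)oxy]-6,8-dimethoxy-2H-chromen-2-one
Conditions: MeI, K2CO3, acetone, 40 °C
Reagents that add atoms: iodomethane, CI
Why: Williamson methylation of the C8' phenol, the only free hydroxyl in 21; both lactones should tolerate carbonate in acetone.

Step 14
Reactants: 22 7-(benzyloxy)-3-[(6,8-dimethoxy-2-oxo-2H-chromen-7-yl)oxy]-6,8-dimethoxy-2H-chromen-2-one
Product: 23 7-hydroxy-3-[(6,8-dimethoxy-2-oxo-2H-chromen-7-yl)oxy]-6,8-dimethoxy-2H-chromen-2-one (target)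
Conditions: BCl3, C6HMe5, CH2Cl2, −78 °C; MeOH
Reagents that add atoms: none
Why: Lewis acid cleavage of the benzyl aryl ether with pentamethylbenzene as a non-basic scavenger of the benzyl cation; at −78 °C the methyl ethers, the enol aryl ether and both lactones should be untouched, and no hydrogenation of the C3'=C4' bond is risked.

## Compound list

1 | 4-(benzyloxy)-3,5-dimethoxybenzaldehyde | COc1cc(C=O)cc(OC)c1OCc1ccccc1 | starting material
2 | 4-(benzyloxy)-2-bromo-3,5-dimethoxybenzaldehyde | COc1cc(C=O)c(Br)c(OC)c1OCc1ccccc1 | intermediate
3 | 2-[4-(benzyloxy)-2-bromo-3,5-dimethoxyphenyl]-1,3-dioxolane | COc1cc(C2OCCO2)c(Br)c(OC)c1OCc1ccccc1 | intermediate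
4 | lithium [3-(benzyloxy)-6-(1,3-dioxolan-2-yl)-2,4-dimethoxyphenyl]trimethoxyborate | [Li+].COc1cc(C2OCCO2)c([B-](OC)(OC)OC)c(OC)c1OCc1ccccc1 | intermediate (not isolated)
5 | 3-(benzyloxy)-6-(1,3-dioxolan-2-yl)-2,4-dimethoxyphenol | COc1cc(C2OCCO2)c(O)c(OC)c1OCc1ccccc1 | intermediate (not isolated)
6 | 4-(benzyloxy)-2-hydroxy-3,5-dimethoxybenzaldehyde | COc1cc(C=O)c(O)c(OC)c1OCc1ccccc1 | intermediate
7 | N-acetylglycine | CC(=O)NCC(=O)O | starting material
8 | N-[7-(benzyloxy)-6,8-dimethoxy-2-oxo-2H-chromen-3-yl]acetamide | CC(=O)Nc1cc2cc(OC)c(OCc3ccccc3)c(OC)c2oc1=O | intermediate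
9 | 7-(benzyloxy)-3-hydroxy-6,8-dimethoxy-2H-chromen-2-one | COc1cc2cc(O)c(=O)oc2c(OC)c1OCc1ccccc1 | intermediate
10 | squaric acid | OC1=C(O)C(=O)C1=O | starting material
11 | 3,4-dichlorocyclobut-3-ene-1,2-dione | ClC1=C(Cl)C(=O)C1=O | intermediate
12 | 3,4-bis{[7-(benzyloxy)-6,8-dimethoxy-2-oxo-2H-chromen-3-yl]oxy}cyclobut-3-ene-1,2-dione | O=C1C(=O)C(Oc2cc3cc(OC)c(OCc4ccccc4)c(OC)c3oc2=O)=C1Oc1cc2cc(OC)c(OCc3ccccc3)c(OC)c2oc1=O | intermediate
13 | 2,3-bis{[7-(benzyloxy)-6,8-dimethoxy-2-oxo-2H-chromen-3-yl]oxy}-4-hydroxycyclobut-2-en-1-one (racemic) | O=C1C(Oc2cc3cc(OC)c(OCc4ccccc4)c(OC)c3oc2=O)=C(Oc2cc3cc(OC)c(OCc4ccccc4)c(OC)c3oc2=O)C1O | intermediate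
14 | 2-{[7-(benzyloxy)-6,8-dimethoxy-2-oxo-2H-chromen-3-yl]oxy}-4-hydroxy-3-methoxycyclobut-2-en-1-one (racemic) | COC1=C(Oc2cc3cc(OC)c(OCc4ccccc4)c(OC)c3oc2=O)C(=O)C1O | intermediate
15 | 4-chloro-2-{[7-(benzyloxy)-6,8-dimethoxy-2-oxo-2H-chromen-3-yl]oxy}-3-methoxycyclobut-2-en-1-one (racemic) | COC1=C(Oc2cc3cc(OC)c(OCc4ccccc4)c(OC)c3oc2=O)C(=O)C1Cl | intermediate (precursor of the key step)
16 | 5-bromo-2H-pyran-2-one | O=c1ccc(Br)co1 | starting material
17 | 5-(tributylstannyl)-2H-pyran-2-one | CCCC[Sn](CCCC)(CCCC)c1ccc(=O)oc1 | intermediate
18 | 2-{[7-(benzyloxy)-6,8-dimethoxy-2-oxo-2H-chromen-3-yl]oxy}-3-methoxy-4-(2-oxo-2H-pyran-5-yl)cyclobut-2-en-1-one (racemic) | COC1=C(Oc2cc3cc(OC)c(OCc4ccccc4)c(OC)c3oc2=O)C(=O)C1c1ccc(=O)oc1 | intermediate (not isolated)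
19 | (3E)-2-{[7-(benzyloxy)-6,8-dimethoxy-2-oxo-2H-chromen-3-yl]oxy}-3-methoxy-4-(2-oxo-2H-pyran-5-yl)buta-1,3-dien-1-one (pyranonyl group cis to C2) | O=C=C(Oc1cc2cc(OC)c(OCc3ccccc3)c(OC)c2oc1=O)/C(OC)=C\c1ccc(=O)oc1 | intermediate (not isolated)
20 | 7-(benzyloxy)-3-[(6-methoxy-2,8-dioxo-8,8a-dihydro-2H-chromen-7-yl)oxy]-6,8-dimethoxy-2H-chromen-2-one (racemic at C8a') | COC1=C(Oc2cc3cc(OC)c(OCc4ccccc4)c(OC)c3oc2=O)C(=O)C2OC(=O)C=CC2=C1 | intermediate (not isolated)
21 | 7-(benzyloxy)-3-[(8-hydroxy-6-methoxy-2-oxo-2H-chromen-7-yl)oxy]-6,8-dimethoxy-2H-chromen-2-one | COc1cc2cc(Oc3c(OC)cc4ccc(=O)oc4c3O)c(=O)oc2c(OC)c1OCc1ccccc1 | intermediate (product of the key step)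
22 | 7-(benzyloxy)-3-[(6,8-dimethoxy-2-oxo-2H-chromen-7-yl)oxy]-6,8-dimethoxy-2H-chromen-2-one | COc1cc2cc(Oc3c(OC)cc4ccc(=O)oc4c3OC)c(=O)oc2c(OC)c1OCc1ccccc1 | intermediate
23 | 7-hydroxy-3-[(6,8-dimethoxy-2-oxo-2H-chromen-7-yl)oxy]-6,8-dimethoxy-2H-chromen-2-one | COc1cc2cc(Oc3c(OC)cc4ccc(=O)oc4c3OC)c(=O)oc2c(OC)c1O | target

## Step count and least certain steps

Total: 14 steps. Longest linear sequence: 12 steps (steps 1 to 5, 7 to 10, 12 to 14). Compound 9 enters step 7 twice, and one equivalent should be recovered in step 9.

**Step 12 (key step, carries the label).** The most likely failure is slow transfer of the electron-poor pyranonyl group from tin to the hindered cyclobutenyl-palladium species. That would leave 15 time to open thermally on its own or to be reduced, and would leave 17 time to lose tin or homocouple. A second failure is interception of ketene 19 (dimerisation, adventitious nucleophiles) before it closes onto the pyranone. The fallback uses known chemistry and gives up the benzannulation. It sets out from 6. The purchasable natural coumarin 7-hydroxy-6,8-dimethoxy-2H-chromen-2-one F1 would be O-alkylated with tert-butyl bromoacetate and K2CO3 to tert-butyl [(6,8-dimethoxy-2-oxo-2H-chromen-7-yl)oxy]acetate F2. Trifluoroacetic acid would free [(6,8-dimethoxy-2-oxo-2H-chromen-7-yl)oxy]acetic acid F3. Perkin–Oglialoro condensation of F3 with 6 (Ac2O, Et3N, 120 °C), the classical route from salicylaldehydes and aryloxyacetic acids to 3-aryloxycoumarins, would close the pyranone of coumarin A and come back to the route at 22. This detour is shorter than the main line.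

**Step 8.** Hydride or tert-butoxide may attack the aryloxy-bearing alkene carbons of 12 instead of a carbonyl, because a diaryl squarate is an activated vinylogous ester; an aryloxy group would then be lost by addition–elimination, or reduction may overrun. The fallback sets out from 11. One chloride would be replaced by methanol to give 3-chloro-4-methoxycyclobut-3-ene-1,2-dione F4, and the other by 9 to give 3-{[7-(benzyloxy)-6,8-dimethoxy-2-oxo-2H-chromen-3-yl]oxy}-4-methoxycyclobut-3-ene-1,2-dione F5. F5 has only one aryloxy site and a strong methoxy donor, so it is closer to the dialkyl squarates for which this mono-reduction is established. LiAlH(OtBu)3 should then attack the carbonyl conjugated with the weaker aryloxy donor, which is also the less hindered one beside C–OMe, and give 14 directly, by-passing step 9. The price is that the position of the carbinol then rests on an electronic bias and must be proved by long-range C–H correlation before going on.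

**Step 9.** The 4-hydroxycyclobutenone may break down in basic methanol (methoxide addition to the ketone with ring cleavage, or methanolysis of a lactone) before the exchange is complete. The fallback sets out from 13 and inverts the order: chlorination with the reagent of step 10 would give 2,3-bis{[7-(benzyloxy)-6,8-dimethoxy-2-oxo-2H-chromen-3-yl]oxy}-4-chlorocyclobut-2-en-1-one F6, which has no free hydroxyl. The beta-aryloxy group of F6 would then be exchanged with methanol and 2,6-lutidine, returning to the route at 15.

**Step 10.** The activated carbinol may ionise to the alkoxy-stabilised cyclobutenyl cation, with allylic transposition and loss of methanol or of the aryloxy group to give cyclobutenediones. The fallback sets out from 14 and avoids a halide altogether: methyl chloroformate and pyridine at −40 °C would give 2-{[7-(benzyloxy)-6,8-dimethoxy-2-oxo-2H-chromen-3-yl]oxy}-3-methoxy-4-oxocyclobut-2-en-1-yl methyl carbonate F7. Zerovalent palladium should ionise this allylic carbonate to the same cyclobutenyl-palladium species; coupling with 17 under the conditions of step 12 would rejoin the route at 18 and hence 21.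

## Further compounds

F1 | step 12 | 7-hydroxy-6,8-dimethoxy-2H-chromen-2-one (isofraxidin, purchased) | COc1cc2ccc(=O)oc2c(OC)c1O
F2 | step 12 | tert-butyl [(6,8-dimethoxy-2-oxo-2H-chromen-7-yl)oxy]acetate | COc1cc2ccc(=O)oc2c(OC)c1OCC(=O)OC(C)(C)C
F3 | step 12 | [(6,8-dimethoxy-2-oxo-2H-chromen-7-yl)oxy]acetic acid | COc1cc2ccc(=O)oc2c(OC)c1OCC(=O)O
F4 | step 8 | 3-chloro-4-methoxycyclobut-3-ene-1,2-dione | COC1=C(Cl)C(=O)C1=O
F5 | step 8 | 3-{[7-(benzyloxy)-6,8-dimethoxy-2-oxo-2H-chromen-3-yl]oxy}-4-methoxycyclobut-3-ene-1,2-dione | COC1=C(Oc2cc3cc(OC)c(OCc4ccccc4)c(OC)c3oc2=O)C(=O)C1=O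
F6 | step 9 | 2,3-bis{[7-(benzyloxy)-6,8-dimethoxy-2-oxo-2H-chromen-3-yl]oxy}-4-chlorocyclobut-2-en-1-one (racemic) | O=C1C(Oc2cc3cc(OC)c(OCc4ccccc4)c(OC)c3oc2=O)=C(Oc2cc3cc(OC)c(OCc4ccccc4)c(OC)c3oc2=O)C1Cl
F7 | step 10 | 2-{[7-(benzyloxy)-6,8-dimethoxy-2-oxo-2H-chromen-3-yl]oxy}-3-methoxy-4-oxocyclobut-2-en-1-yl methyl carbonate (racemic) | COC(=O)OC1C(OC)=C(Oc2cc3cc(OC)c(OCc4ccccc4)c(OC)c3oc2=O)C1=O
A1 | alternative 1 | 7-(benzyloxy)-3-[(6,8-dimethoxy-2-oxo-2H-chromen-7-yl)oxy]-6,8-dimethoxy-2H-chromen-2-one (identical with 22) | COc1cc2cc(Oc3c(OC)cc4ccc(=O)oc4c3OC)c(=O)oc2c(OC)c1OCc1ccccc1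
A2 | alternative 1 | (Z)-3-[4-(benzyloxy)-3,5-dimethoxyphenyl]-2-{4-[(E)-2-carboxyethenyl]-2,6-dimethoxyphenoxy}prop-2-enoic acid | COc1cc(/C=C(\Oc2c(OC)cc(/C=C/C(=O)O)cc2OC)C(=O)O)cc(OC)c1OCc1ccccc1
A3 | alternative 2 | 7-(benzyloxy)-3-[(6,8-dimethoxy-2H-chromen-7-yl)oxy]-6,8-dimethoxy-2H-chromen-2-one | COc1cc2cc(Oc3c(OC)cc4c(c3OC)OCC=C4)c(=O)oc2c(OC)c1OCc1ccccc1
A4 | alternative 2 | 7-(benzyloxy)-3-[2,6-dimethoxy-3-(prop-2-yn-1-yloxy)phenoxy]-6,8-dimethoxy-2H-chromen-2-one | COc1cc2cc(Oc3c(OC)ccc(OCC#C)c3OC)c(=O)oc2c(OC)c1OCc1ccccc1
A5 | alternative 3 | 7-(benzyloxy)-4-hydroxy-3-[(6,8-dimethoxy-2-oxo-2H-chromen-7-yl)oxy]-6,8-dimethoxy-2H-chromen-2-one | COc1cc2c(O)c(Oc3c(OC)cc4ccc(=O)oc4c3OC)c(=O)oc2c(OC)c1OCc1ccccc1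
A6 | alternative 3 | methyl 4-(benzyloxy)-2-({[(6,8-dimethoxy-2-oxo-2H-chromen-7-yl)oxy]acetyl}oxy)-3,5-dimethoxybenzoate | COC(=O)c1cc(OC)c(OCc2ccccc2)c(OC)c1OC(=O)COc1c(OC)cc2ccc(=O)oc2c1OC
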